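The target is made in the first step below, with free catalyst returned at each turn, so its amount at 20 s depends on how much catalyst stays free, and for how long.

    starting material + dissolved gas + free catalyst → free catalyst + target (k1 = 5.1 × 10⁷ L² mol⁻² s⁻¹)
    gas phase ⇌ dissolved gas, rate k2*(csat - [dissolved gas]) (k2 = 190 s⁻¹, csat = 0.044 mM)
    2 dissolved gas → homo dimer (k3 = 1700 L mol⁻¹ s⁻¹)
    2 free catalyst → spent catalyst B (k4 = 1700 L mol⁻¹ s⁻¹)
    free catalyst + impurity → spent catalyst A (k5 = 1.2 × 10⁶ L mol⁻¹ s⁻¹)

starting material 1.0 mM; gas phase 0.044 mM (held); free catalyst 50 µM; impurity 45 µM; time 20 s

1. the target standing at 20 s, as a percentage of the starting material charged
2. concentration of dissolved gas in solution at 20 s, in percent of saturation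

- where a step has two of a species, its rate is k times that concentration squared, and two are used at each turn
- at the start none of the gas is dissolved
- run time (flask): 20 s

Which numbers must I know well? The charges come first. The impurity removes its equivalent of catalyst, leaving an excess of 5.00 µM. The catalyst charge is ten times that excess and the impurity charge 9.00 times it, so a small share of error on either charge arrives magnified by those factors in the excess. The impurity's rate constant matters little: against the excess, the decay time of the impurity is about 0.167 s, far shorter than 20 s, and at the start it takes catalyst 320 times faster than catalyst dimerisation does. The transfer coefficient and the rate constant of the dissolved gas dimerisation matter little too. Transfer at 190 s⁻¹ is far faster than the 2.55 s⁻¹ at which the whole catalyst charge would draw on dissolved gas, and than the 0.150 s⁻¹ at which dissolved gas dimerises at saturation. So I hold [dissolved gas] at 99.8 % of saturation, treating it as saturated.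

Starting material then falls pseudo-first-order, with a constant that shrinks as [free catalyst] pairs off. I reckon [free catalyst] as the excess over 1 + u, where u is 2 times the catalyst dimerisation constant, the excess and the time. Here u reaches 0.340, below 1, so the catalyst dimerisation constant trims the mean catalyst to 86.1 % of the excess. The first step's constant and the saturation enter in direct proportion, so both must be known well. Integrating gives 0.193, the turnover exponent: the natural logarithm of charged over remaining starting material. The target is therefore 17.6 %.

The forecast gives 17.5 % and 99.8 %, holding that “the solution stays essentially saturated”, with its target a shade below mine.

The simulation gives 17.4 % of target and 99.8 % of saturation, and the exponent read from that target is 0.191, beside my 0.193. A neighbouring flask charged with 0.085 mM of free catalyst, all else unchanged, has an excess of 40.0 µM, which makes u 2.72. Its exponent is 0.867, so the excess grows 8.00 times but the exponent 4.49 times. That gives 58.0 % by hand, and that neighbouring flask holds 57.7 % of target.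

The numbers of this flask were set for the occasion; the result is computed.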